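**Retrosynthetic overview**

- Feature: in the open chain C1 (ArOCH2)–C2 (CH–OOH)–C3 (=CH2)–C4–C5 (C=O)–C6=C7, the aryl ether oxygen on C1 and the hydroperoxide oxygen on C2 are vicinal and sit next to C3, which can begin as an aldehyde carbon. That is acrolein after a nucleophile has added at C1 and an electrophile at C2.
- Late disconnections: C2–OOH from its 2-methoxyprop-2-yl peroxyketal; the C5 enone from oxidative 1,3-transposition of a C7 tertiary allylic alcohol; the C3–C4 bond and the C3 exo-methylene from ruthenium alkene–alkyne coupling of a C3 terminal alkyne with 2-methylpent-4-en-2-ol; the alkyne from the C3 aldehyde.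
- Key disconnection: the C3 aldehyde with its C1–OAr bond, C2–OO bond and C2 stereocentre from acrolein, methyl vanillate and singlet oxygen under an (R)-diarylprolinol silyl ether.
- No ring is formed in the route; the only ring, the benzene ring, is bought in methyl vanillate.

Key step: step 1

Assumption: singlet oxygen is taken to obey the same steric face-shielding as other α-heterofunctionalisations of enamines of diarylprolinol silyl ethers, so the (R)-catalyst, (R)-2-[diphenyl(trimethylsilyloxy)methyl]pyrrolidine (C[Si](C)(C)OC(c1ccccc1)(c1ccccc1)[C@H]1CCCN1), is specified; if the sense were reversed, its enantiomer would be used.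

**Route**

Step 1
Reactants: 1 methyl vanillate; 2 acrolein; 3 dioxygen (as singlet oxygen)
Product: 5 methyl 4-[(2R)-2-hydroperoxy-3-oxopropoxy]-3-methoxybenzoate, via catalyst-bound aryloxy enamine 4 (not isolated)
Conditions: 1 (1.5 equiv), (R)-2-[diphenyl(trimethylsilyloxy)methyl]pyrrolidine (20 mol%), PhCO2H (20 mol%), meso-tetraphenylporphyrin (1 mol%), O2 bubbling, white LED, CH2Cl2, −20 °C, 2 added slowly; cold SiO2 plug, used at once
Reagents that add atoms: none
Why: Proposed new method: the amine condenses with acrolein 2 to an iminium ion, to which the acidic phenol 1 adds reversibly at C1 (oxa-Michael) to give the E-enamine 4; acrolein has no enolisable position, so only the phenol adduct can become an enamine and be oxygenated. Singlet oxygen then attacks the nucleophilic C2 of 4 to give a peroxy-iminium zwitterion, which is protonated by benzoic acid or the phenol and hydrolysed to 5 with release of the amine, and this irreversible capture should pull the unfavourable oxa-Michael equilibrium forward. The closest known reactions are amine-catalysed iminium–enamine cascades of enals (hetero-Michael addition followed by α-heterofunctionalisation) and the amine-catalysed α-oxygenation of saturated aldehydes with singlet oxygen. No ring is closed. The C2 stereocentre is set in the oxygenation: in the s-trans E-enamine the CPh2(OSiMe3) group of the (R)-catalyst blocks one face and oxygen enters on the other, which by the usual shielding model should give the (2R)-aldehyde. The step needs chemoselectivity (oxygenation of the enamine and not of the phenol or amine, protonation of the zwitterion and not dioxetane closure with C2–C3 cleavage, no epoxidation of acrolein by the product hydroperoxide), which the electron-poor para-ester phenol, the protic additive, −20 °C and slow addition of acrolein to excess phenol are meant to secure.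

Step 2
Reactants: 5 methyl 4-[(2R)-2-hydroperoxy-3-oxopropoxy]-3-methoxybenzoate
Product: 6 methyl 3-methoxy-4-{(2R)-2-[(2-methoxypropan-2-yl)peroxy]-3-oxopropoxy}benzoate
Conditions: 2-methoxypropene (3 equiv), PPTS (5 mol%), CH2Cl2, 0 °C; Et3N quench, Et3N-deactivated SiO2
Reagents that add atoms: 2-methoxypropene, C=C(C)OC
Why: Acid-catalysed addition of the hydroperoxide O–H across the enol ether (peroxyketal protection) is fast at 0 °C, creates no stereocentre because the ketal carbon carries two methyl groups, and removes the acidic OOH before the aldehyde is exposed to base.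

Step 3
Reactants: 6 methyl 3-methoxy-4-{(2R)-2-[(2-methoxypropan-2-yl)peroxy]-3-oxopropoxy}benzoate
Product: 7 methyl 3-methoxy-4-({(2S)-2-[(2-methoxypropan-2-yl)peroxy]but-3-yn-1-yl}oxy)benzoate
Conditions: dimethyl (1-diazo-2-oxopropyl)phosphonate (1.3 equiv), K2CO3 (2 equiv), MeOH, 0 °C
Reagents that add atoms: dimethyl (1-diazo-2-oxopropyl)phosphonate (Ohira–Bestmann reagent), COP(=O)(OC)C(=[N+]=[N-])C(C)=O
Why: Ohira–Bestmann variant of the Seyferth–Gilbert homologation, in which the diazomethylphosphonate anion adds to the aldehyde and loss of dimethyl phosphate and N2 with 1,2-hydrogen shift gives the terminal alkyne; the peroxyketal is base-stable, the methyl ester is degenerate in MeOH, and carbonate at 0 °C should let addition to the electrophilic α-peroxy aldehyde outrun enolisation, so C2 keeps its configuration (the descriptor becomes S only through the priority change).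

Step 4
Reactants: 7 methyl 3-methoxy-4-({(2S)-2-[(2-methoxypropan-2-yl)peroxy]but-3-yn-1-yl}oxy)benzoate; 8 2-methylpent-4-en-2-ol
Product: 9 methyl 4-({(2S,5E)-7-hydroxy-2-[(2-methoxypropan-2-yl)peroxy]-7-methyl-3-methylideneoct-5-en-1-yl}oxy)-3-methoxybenzoate
Conditions: 8 (3 equiv), [CpRu(MeCN)3]PF6 (10 mol%), degassed acetone, rt
Reagents that add atoms: none
Why: Ruthenium-catalysed alkene–alkyne coupling (formal intermolecular Alder-ene reaction): oxidative cyclisation on the CpRu cation (divalent ruthenium) joins the internal alkyne carbon C3 to the terminal alkene carbon, and β-hydride elimination then reductive elimination should give the branched 1,4-diene with the C3 exo-methylene and an E C5=C6 alkene under neutral conditions that leave the peroxyketal, the tertiary alcohol and C2 alone.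

Step 5
Reactants: 9 methyl 4-({(2S,5E)-7-hydroxy-2-[(2-methoxypropan-2-yl)peroxy]-7-methyl-3-methylideneoct-5-en-1-yl}oxy)-3-methoxybenzoate
Product: 10 methyl 3-methoxy-4-({(2S)-2-[(2-methoxypropan-2-yl)peroxy]-7-methyl-3-methylidene-5-oxooct-6-en-1-yl}oxy)benzoate
Conditions: 2,2,6,6-tetramethyl-1-oxopiperidinium tetrafluoroborate (TEMPO+ BF4−, 2.5 equiv), MeCN, 0 °C to rt; aq. NaHCO3 quench
Reagents that add atoms: none
Why: Oxoammonium-mediated oxidative 1,3-transposition of a tertiary allylic alcohol (the oxoammonium counterpart of the Babler–Dauben oxidation) moves the C7 oxygen to C5 and oxidises the resulting secondary allylic alcohol to the C5 ketone conjugated with the new C6=C7 alkene, which has no geometry because C7 carries two methyl groups; no stereocentre is touched.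

Step 6
Reactants: 10 methyl 3-methoxy-4-({(2S)-2-[(2-methoxypropan-2-yl)peroxy]-7-methyl-3-methylidene-5-oxooct-6-en-1-yl}oxy)benzoate
Product: 11 methyl 4-{[(2S)-2-hydroperoxy-7-methyl-3-methylidene-5-oxooct-6-en-1-yl]oxy}-3-methoxybenzoate (target)
Conditions: AcOH/THF/H2O (4:2:1), rt
Reagents that add atoms: none
Why: Mild acid hydrolysis of the mixed peroxyketal through its oxocarbenium ion frees the hydroperoxide without breaking the O–O bond, and acetic acid is too weak to move the C3 exo-methylene into conjugation or to ionise the allylic C2–O bond, so the (2S) centre from step 1 is kept.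

**Compound list**

1 | methyl vanillate (methyl 4-hydroxy-3-methoxybenzoate) | COC(=O)c1ccc(O)c(OC)c1 | starting material
2 | acrolein (prop-2-enal) | C=CC=O | starting material
3 | dioxygen (used as singlet oxygen) | O=O | starting material
4 | methyl 3-methoxy-4-{[(2E)-3-{(2R)-2-[diphenyl(trimethylsilyloxy)methyl]pyrrolidin-1-yl}prop-2-en-1-yl]oxy}benzoate (catalyst-bound enamine) | COC(=O)c1ccc(OC/C=C/N2CCC[C@@H]2C(O[Si](C)(C)C)(c2ccccc2)c2ccccc2)c(OC)c1 | intermediate
5 | methyl 4-[(2R)-2-hydroperoxy-3-oxopropoxy]-3-methoxybenzoate | O=C[C@@H](COc1ccc(C(=O)OC)cc1OC)OO | intermediate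
6 | methyl 3-methoxy-4-{(2R)-2-[(2-methoxypropan-2-yl)peroxy]-3-oxopropoxy}benzoate | O=C[C@@H](COc1ccc(C(=O)OC)cc1OC)OOC(C)(C)OC | intermediate
7 | methyl 3-methoxy-4-({(2S)-2-[(2-methoxypropan-2-yl)peroxy]but-3-yn-1-yl}oxy)benzoate | C#C[C@@H](COc1ccc(C(=O)OC)cc1OC)OOC(C)(C)OC | intermediate
8 | 2-methylpent-4-en-2-ol | C=CCC(C)(C)O | starting material
9 | methyl 4-({(2S,5E)-7-hydroxy-2-[(2-methoxypropan-2-yl)peroxy]-7-methyl-3-methylideneoct-5-en-1-yl}oxy)-3-methoxybenzoate | C=C(C/C=C/C(C)(C)O)[C@@H](COc1ccc(C(=O)OC)cc1OC)OOC(C)(C)OC | intermediate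
10 | methyl 3-methoxy-4-({(2S)-2-[(2-methoxypropan-2-yl)peroxy]-7-methyl-3-methylidene-5-oxooct-6-en-1-yl}oxy)benzoate | C=C(CC(=O)C=C(C)C)[C@@H](COc1ccc(C(=O)OC)cc1OC)OOC(C)(C)OC | intermediate
11 | methyl 4-{[(2S)-2-hydroperoxy-7-methyl-3-methylidene-5-oxooct-6-en-1-yl]oxy}-3-methoxybenzoate | C=C(CC(=O)C=C(C)C)[C@@H](COc1ccc(C(=O)OC)cc1OC)OO | target

**Totals**

Total step count: 6. Longest linear sequence: 6 steps (from 1, 2 and 3 to 11).

**Steps most likely to fail**

Step 1 (proposed new method). The oxa-Michael equilibrium may leave too little enamine for capture. Singlet oxygen may instead consume the amine or the phenol. The zwitterion may close to a dioxetane and cleave C2–C3. The product hydroperoxide may epoxidise free acrolein, and facial selectivity at C2 may be poor. The fallback separates the two bond formations and uses only known reactions, setting out from 1. Alkylation of 1 with 3-bromopropan-1-ol (K2CO3, DMF, 60 °C) should give methyl 4-(3-hydroxypropoxy)-3-methoxybenzoate F1. Dess–Martin periodinane (NaHCO3, CH2Cl2, 0 °C) should oxidise it to methyl 3-methoxy-4-(3-oxopropoxy)benzoate F2. The known amine-catalysed α-oxygenation of this saturated aldehyde with singlet oxygen (same (R)-catalyst, meso-tetraphenylporphyrin, O2, white LED, CH2Cl2, −20 °C), now without free acrolein or phenol in the flask, should give 5, where the route is rejoined.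

Step 4. The electron-rich divalent ruthenium centre may reduce or cleave the O–O bond. The branched, oxygenated propargylic position may also steer C–C bond formation to the terminal alkyne carbon and give the linear diene. The fallback sets out from aldehyde 6 and avoids the alkyne, so it also bypasses the base-sensitive step 3.
- Allylboronic acid pinacol ester (CH2Cl2, rt) should add to 6 to give the homoallylic alcohol methyl 4-({(2R)-3-hydroxy-2-[(2-methoxypropan-2-yl)peroxy]hex-5-en-1-yl}oxy)-3-methoxybenzoate F3 as a mixture of C3 epimers.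
- Dess–Martin periodinane (NaHCO3, CH2Cl2, 0 °C) should give the ketone methyl 3-methoxy-4-({(2R)-2-[(2-methoxypropan-2-yl)peroxy]-3-oxohex-5-en-1-yl}oxy)benzoate F4.
- Wittig methylenation (Ph3PCH3Br, KN(SiMe3)2, THF, −78 to 0 °C) should give the diene methyl 3-methoxy-4-({(2S)-2-[(2-methoxypropan-2-yl)peroxy]-3-methylidenehex-5-en-1-yl}oxy)benzoate F5.
- Cross-metathesis of the monosubstituted alkene of F5 with excess 2-methylbut-3-en-2-ol (second-generation Grubbs catalyst RuCl2(H2IMes)(PCy3)(=CHPh), CH2Cl2, 40 °C) should give 9, where the route is rejoined. Ruthenium alkylidenes are known to tolerate dialkyl peroxides.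

Step 5. Acid released from the oxoammonium salt may strip the peroxyketal, after which the freed hydroperoxide can be oxidised. The oxoammonium cation may attack the 1,1-disubstituted alkene in an ene-type reaction. The C3 exo-methylene may migrate into conjugation with the new ketone. The fallback separates isomerisation from oxidation and sets out from 9. Triphenylsilyl perrhenate Ph3SiOReO3 (heptavalent rhenium, 5 mol%, Et2O, 0 °C) should equilibrate 9 by 1,3-transposition with the secondary allylic alcohol methyl 4-({(2S)-5-hydroxy-2-[(2-methoxypropan-2-yl)peroxy]-7-methyl-3-methylideneoct-6-en-1-yl}oxy)-3-methoxybenzoate F6 (both C5 epimers). MnO2 (CH2Cl2, rt) oxidises only this secondary allylic alcohol and should give 10, where the route is rejoined; unchanged 9 is recycled.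

**Further compounds**

F1 | step 1 | methyl 4-(3-hydroxypropoxy)-3-methoxybenzoate | COC(=O)c1ccc(OCCCO)c(OC)c1
F2 | step 1 | methyl 3-methoxy-4-(3-oxopropoxy)benzoate | COC(=O)c1ccc(OCCC=O)c(OC)c1
F3 | step 4 | methyl 4-({(2R)-3-hydroxy-2-[(2-methoxypropan-2-yl)peroxy]hex-5-en-1-yl}oxy)-3-methoxybenzoate (C3 epimers) | C=CCC(O)[C@@H](COc1ccc(C(=O)OC)cc1OC)OOC(C)(C)OC
F4 | step 4 | methyl 3-methoxy-4-({(2R)-2-[(2-methoxypropan-2-yl)peroxy]-3-oxohex-5-en-1-yl}oxy)benzoate | C=CCC(=O)[C@@H](COc1ccc(C(=O)OC)cc1OC)OOC(C)(C)OC
F5 | step 4 | methyl 3-methoxy-4-({(2S)-2-[(2-methoxypropan-2-yl)peroxy]-3-methylidenehex-5-en-1-yl}oxy)benzoate | C=CCC(=C)[C@@H](COc1ccc(C(=O)OC)cc1OC)OOC(C)(C)OC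
F6 | step 5 | methyl 4-({(2S)-5-hydroxy-2-[(2-methoxypropan-2-yl)peroxy]-7-methyl-3-methylideneoct-6-en-1-yl}oxy)-3-methoxybenzoate (C5 epimers) | C=C(CC(O)C=C(C)C)[C@@H](COc1ccc(C(=O)OC)cc1OC)OOC(C)(C)OC
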